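**Retrosynthetic overview**
- The target is the tyrosol ester of unbranched tetracontanoic acid. Disconnect the acyl C–O bond: a chemoselective Fischer esterification at the primary alcohol, leaving the phenol free.
- Disconnect the C40 acid at C18–C19 into a C22 Grignard reagent and a C18 ω-bromo acid, joined by copper-catalysed sp3–sp3 coupling on the magnesium carboxylate.
- No ring is formed: the only ring, the phenol ring, is bought as part of tyrosol.
- The target has no stereocentre, so no stereocontrol is needed.

Assumption: the acyl chain is read as unbranched tetracontanoyl (40 carbons counting C=O), the molecule is achiral so the "single enantiomer" is the compound itself, and tetracontanoic acid is treated as not being a catalogue item and is therefore built from catalogue C22 and C18 pieces.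

**Route**

Step 1
Reactants: 1 1-bromodocosane; 2 18-bromooctadecanoic acid
Product: 6 tetracontanoic acid, via docosylmagnesium bromide 3 (not isolated), via chloromagnesium 18-bromooctadecanoate 4 (not isolated), via chloromagnesium tetracontanoate 5 (not isolated)
Conditions: (a) 1 (1.5 equiv), Mg, THF, 50 °C; (b) 2, MeMgCl (1.0 equiv), THF, −20 °C; (c) add warm 3 to 4, Li2CuCl4 (3 mol%), THF, −10 °C → rt; (d) aq. HCl
Reagents that add atoms: none
Why: Kochi-type copper-catalysed sp3–sp3 Grignard cross-coupling, in which the C22 Grignard 3 displaces the primary bromide of the C18 ω-bromo acid while its CO2H is masked as the inert halomagnesium carboxylate 4, so acidification gives the C40 acid (22 + 18 carbons) with no stereocentre formed.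

Step 2
Reactants: 6 tetracontanoic acid; 7 tyrosol, 2-(4-hydroxyphenyl)ethanol
Product: 8 2-(4-hydroxyphenyl)ethyl tetracontanoate (target)
Conditions: 7 (3 equiv), TsOH·H2O (10 mol%), toluene, reflux, Dean–Stark; product precipitated with MeOH
Reagents that add atoms: none
Why: Fischer esterification driven by azeotropic water removal acylates only the primary alcohol of 7, because aryl esters are strongly disfavoured under reversible acid catalysis, so the phenol needs no protection and no stereocentre is involved.

**Compound list**
1 | 1-bromodocosane | CCCCCCCCCCCCCCCCCCCCCCBr | starting material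
2 | 18-bromooctadecanoic acid | BrCCCCCCCCCCCCCCCCCC(=O)O | starting material
3 | docosylmagnesium bromide | CCCCCCCCCCCCCCCCCCCCCC[Mg]Br | intermediate
4 | chloromagnesium 18-bromooctadecanoate | BrCCCCCCCCCCCCCCCCCC(=O)O[Mg]Cl | intermediate
5 | chloromagnesium tetracontanoate | CCCCCCCCCCCCCCCCCCCCCCCCCCCCCCCCCCCCCCCC(=O)O[Mg]Cl | intermediate
6 | tetracontanoic acid | CCCCCCCCCCCCCCCCCCCCCCCCCCCCCCCCCCCCCCCC(=O)O | intermediate
7 | tyrosol, 2-(4-hydroxyphenyl)ethanol | OCCc1ccc(O)cc1 | starting material
8 | 2-(4-hydroxyphenyl)ethyl tetracontanoate (CNP0197010.0, achiral) | CCCCCCCCCCCCCCCCCCCCCCCCCCCCCCCCCCCCCCCC(=O)OCCc1ccc(O)cc1 | target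

**Summary**
Total step count: 2. Longest linear sequence: 2 steps (1 → 6 → 8).

Steps most likely to fail: the route has only two steps, so both are ranked and there is no third.

Most likely to fail is step 1. The C22 Grignard reagent and the magnesium salt 4 are poorly soluble in the cold, and Wurtz homocoupling or simple reduction of the Grignard reagent can compete with the cross-coupling. The fallback sets out from 1 and comes back to the route at 6. It replaces the sp3–sp3 coupling by an acetylide alkylation. Purchased 17-octadecynoic acid F1 is doubly deprotonated (n-BuLi, 2.1 equiv, THF/DMPU, −40 → 0 °C) to lithium 18-lithiooctadec-17-ynoate F2. Alkylation of this with 1 (0 → 45 °C) gives lithium tetracont-17-ynoate F3, and acidic work-up gives tetracont-17-ynoic acid F4. Hydrogenation of the triple bond (H2, Pd/C, THF, 50 °C) then gives 6.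

Second is step 2. The C40 acid is sparingly soluble, so conversion may be incomplete, and some acylation of the phenol cannot be excluded. The fallback sets out from 7 and comes back to the route at 8. It uses a protecting group instead of relying on chemoselectivity. Compound 7 is benzylated at the phenol only (BnBr, K2CO3, acetone, reflux) to give 2-[4-(benzyloxy)phenyl]ethanol F5. Steglich coupling of this alcohol with 6 (DCC, DMAP, CHCl3, 45 °C) gives 2-[4-(benzyloxy)phenyl]ethyl tetracontanoate F6. Hydrogenolysis of the benzyl ether (H2, Pd/C, THF/EtOAc, 45 °C) gives 8.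

**Further compounds**
F1 | step 1 | 17-octadecynoic acid | C#CCCCCCCCCCCCCCCCC(=O)O
F2 | step 1 | lithium 18-lithiooctadec-17-ynoate | [Li]C#CCCCCCCCCCCCCCCCC(=O)O[Li]
F3 | step 1 | lithium tetracont-17-ynoate | CCCCCCCCCCCCCCCCCCCCCCC#CCCCCCCCCCCCCCCCC(=O)O[Li]
F4 | step 1 | tetracont-17-ynoic acid | CCCCCCCCCCCCCCCCCCCCCCC#CCCCCCCCCCCCCCCCC(=O)O
F5 | step 2 | 2-[4-(benzyloxy)phenyl]ethanol | OCCc1ccc(OCc2ccccc2)cc1
F6 | step 2 | 2-[4-(benzyloxy)phenyl]ethyl tetracontanoate | CCCCCCCCCCCCCCCCCCCCCCCCCCCCCCCCCCCCCCCC(=O)OCCc1ccc(OCc2ccccc2)cc1
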